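## Retrosynthetic overview

1. Feature: on ring A the edge C5–C6–C7–C8 carries OH, OMe, OH, OMe. This is the oxygen pattern of C1–C4 of methyl 2,4-dimethoxyacetoacetate, and the other two ring A carbons, C4a and C8a, are the α- and β-carbons of the ring C enone. Ring A is also symmetric about the C7···C4a axis, so any opening and reclosure of ring C is degenerate.
2. Endgame: target ⇒ flavone 3',4'-dibenzyl ether (hydrogenolysis) ⇒ racemic flavanone (C2–C3 dehydrogenation).
3. Key cut: C4a–C5 and C8–C8a of the flavanone ⇒ 1,2,4-trimethoxy-1,3-bis(trimethylsilyloxy)buta-1,3-diene plus a 2-aryl-2,3-dihydro-4H-pyran-4-one with a leaving group X on C5. A [4+2] addition followed by loss of HX and MeOH builds aromatic ring A.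
4. X is phenylsulfinyl, not halogen. Suprafacial addition places X on C4a cis to C8a–H, and no second carbonyl acidifies that hydrogen, so anti or E1cB loss of HBr has no path, whereas thermal syn loss of PhSOH fits. The sulfinyl group also activates the push–pull C5=C6 bond and is installed without a reagent that could brominate ring B.
5. Ring order: B (bought as 3,4-dihydroxy-5-methoxybenzaldehyde), then C (hetero-Diels–Alder with 1-methoxy-3-(trimethylsilyloxy)butadiene), then A. The diene comes from the self-Claisen product of methyl methoxyacetate by two silylations.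

Key step: step 8

Assumption: C2 of ring C and the sulfoxide sulfur are stereogenic only in intermediates. These are carried as racemates or diastereomer mixtures, because the target is achiral and both centres disappear (sulfur in step 8, C2 in step 9).

## Route

Step 1
Reactants: 1 3,4-dihydroxy-5-methoxybenzaldehyde
Product: 2 3,4-bis(benzyloxy)-5-methoxybenzaldehyde
Conditions: BnBr (2.3 equiv), K2CO3 (2.5 equiv), DMF, 60 °C
Reagents that add atoms: benzyl bromide, BrCc1ccccc1
Why: Williamson etherification of both phenoxides with a primary benzylic halide, to which the aldehyde and the methyl ether are inert.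

Step 2
Reactants: 2 3,4-bis(benzyloxy)-5-methoxybenzaldehyde; 3 (E)-1-methoxy-3-(trimethylsilyloxy)buta-1,3-diene
Product: 5 2-[3,4-bis(benzyloxy)-5-methoxyphenyl]-2,3-dihydro-4H-pyran-4-one (racemic), via silyl enol ether cycloadduct 4 (not isolated)
Conditions: ZnCl2 (0.5 equiv), THF, 25 °C; then TFA (cat.), CH2Cl2, 0 → 25 °C
Reagents that add atoms: none
Why: Lewis-acid-promoted hetero-Diels–Alder reaction of an aromatic aldehyde with a 1-alkoxy-3-silyloxydiene closes ring C, acid then removes the silyl group and expels methanol to give the enone, and the C2 centre forms without control as a racemate that step 9 erases.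

Step 3
Reactants: 5 2-[3,4-bis(benzyloxy)-5-methoxyphenyl]-2,3-dihydro-4H-pyran-4-one
Product: 7 2-[3,4-bis(benzyloxy)-5-methoxyphenyl]-5-(phenylthio)-2,3-dihydro-4H-pyran-4-one (racemic), via chloro sulfide adduct 6 (not isolated)
Conditions: PhSCl (1.05 equiv), CH2Cl2, −78 → 0 °C; then Et3N (1.5 equiv), 0 → 25 °C
Reagents that add atoms: benzenesulfenyl chloride, ClSc1ccccc1
Why: Sulfenyl chloride addition followed by dehydrochlorination, the usual way to 2-(phenylthio)enones, puts sulfur on the nucleophilic C5 and chloride on the oxygen-stabilised C6, Et3N then removes the acidic C5–H (E1cB), and PhSCl is too mild to attack the trialkoxyphenyl ring.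

Step 4
Reactants: 7 2-[3,4-bis(benzyloxy)-5-methoxyphenyl]-5-(phenylthio)-2,3-dihydro-4H-pyran-4-one
Product: 8 2-[3,4-bis(benzyloxy)-5-methoxyphenyl]-5-(phenylsulfinyl)-2,3-dihydro-4H-pyran-4-one (racemic, both sulfur epimers)
Conditions: mCPBA (1.0 equiv), CH2Cl2, −40 → 0 °C
Reagents that add atoms: 3-chloroperoxybenzoic acid, O=C(OO)c1cccc(Cl)c1
Why: Peracid oxidation of a sulfide to the sulfoxide with one equivalent at low temperature stops before the sulfone and leaves the electron-poor C5=C6 bond alone, and the uncontrolled sulfur configuration does not matter because sulfur leaves in step 8.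

Step 5
Reactants: 9 methyl methoxyacetate (two molecules)
Product: 10 methyl 2,4-dimethoxy-3-oxobutanoate (racemic, enolisable)
Conditions: NaH (0.55 equiv per ester), THF, 60 °C; then cold 1 M HCl
Reagents that add atoms: none
Why: Claisen self-condensation of an α-alkoxy ester, driven by deprotonation of the β-keto ester product, sets the C1–C4 chain with its four oxygens in one operation.

Step 6
Reactants: 10 methyl 2,4-dimethoxy-3-oxobutanoate
Product: 11 methyl 2,4-dimethoxy-3-(trimethylsilyloxy)but-2-enoate (E/Z mixture)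
Conditions: TMSCl (1.5 equiv), Et3N (1.6 equiv), toluene, 25 °C
Reagents that add atoms: chlorotrimethylsilane, C[Si](C)(C)Cl
Why: Amine-mediated O-silylation of a β-keto ester gives the conjugated silyl enol ether, and any regioisomeric enol ether towards C4 would converge on the same diene in step 7.

Step 7
Reactants: 11 methyl 2,4-dimethoxy-3-(trimethylsilyloxy)but-2-enoate
Product: 13 1,2,4-trimethoxy-1,3-bis(trimethylsilyloxy)buta-1,3-diene (one geometric isomer drawn), via lithium dienolate 12 (not isolated)
Conditions: LDA (1.2 equiv), THF, −78 °C; then TMSCl (1.3 equiv), −78 → 0 °C; filtered under argon, used crude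
Reagents that add atoms: chlorotrimethylsilane, C[Si](C)(C)Cl
Why: Kinetic γ-deprotonation of a β-silyloxy enoate and O-silylation of the dienolate is the standard two-stage preparation of 1-alkoxy-1,3-bis(silyloxy)dienes, and it is known for 2-alkoxy and for 4-alkoxy members.

Step 8
Reactants: 8 2-[3,4-bis(benzyloxy)-5-methoxyphenyl]-5-(phenylsulfinyl)-2,3-dihydro-4H-pyran-4-one; 13 1,2,4-trimethoxy-1,3-bis(trimethylsilyloxy)buta-1,3-diene
Product: 17 2-[3,4-bis(benzyloxy)-5-methoxyphenyl]-5,7-dihydroxy-6,8-dimethoxychroman-4-one (racemic flavanone), via sulfinyl cycloadduct 14 (not isolated), via cyclohexadiene ketal 15 (not isolated), via bis-silyl ether 16 (not isolated)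
Conditions: 13 (3 equiv, the excess also takes up PhSOH and MeOH), toluene, argon, 25 → 80 °C; then 1 M HCl, THF, 25 °C
Reagents that add atoms: none
Why: Proposed new method: the CH(OMe) terminus of 13, which is the vinylogous end of the silyl ketene acetal and its least hindered carbon, bonds to C6 of 8 (β to both C=O and S=O, target C8a) while the ketene acetal carbon bonds to C5 (target C4a), either in a concerted, strongly asynchronous [4+2] addition or by Mukaiyama–Michael addition and collapse of the zwitterion (enolate carbon C4a onto the dialkoxycarbenium carbon C5), so ring A closes as the new six-membered carbocycle of 14. Because the addition is suprafacial, the sulfinyl group on C4a lies cis to C8a–H, its only β-hydrogen, which is the geometry the five-centre thermal syn elimination of benzenesulfenic acid needs and which leads to 15, whereas a halide at C4a would need an anti hydrogen or a second acidifying carbonyl as in haloquinone adducts, and this adduct has neither. In 15 the C5 ketal is doubly allylic and C8–H is the γ-hydrogen of the restored enone, so 1,4-loss of methanol aromatises ring A to 16 and dilute acid frees the C5 and C7 hydroxyls. The closest known reactions are the cycloaddition/sulfoxide-elimination sequences of 2-sulfinylquinones and 2-sulfinylcycloalkenones with oxygenated dienes, the eliminative aromatisations of 1-alkoxy-1,3-bis(silyloxy)dienes with haloquinones, and conjugate addition/sulfoxide elimination on 3-sulfinylchromones, but a 5-sulfinyl-2,3-dihydropyran-4-one has not served as the dienophile. No stereocentre made here survives (C4a, C5, C8 and C8a all become sp2 and sulfur leaves), and C2 stays racemic. The step needs regio- and chemoselectivity: the 1-OMe, 1-OSiMe3 and 3-OSiMe3 donors outweigh the 2- and 4-OMe groups in pushing electron density to C4 of the diene, the dienophile has a single polarised C=C whose ring-locked s-trans enone cannot act as a heterodiene, and Lewis acids are left out so that silyl transfer to the sulfoxide oxygen (Pummerer-type loss) is held back.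

Step 9
Reactants: 17 2-[3,4-bis(benzyloxy)-5-methoxyphenyl]-5,7-dihydroxy-6,8-dimethoxychroman-4-one
Product: 18 2-[3,4-bis(benzyloxy)-5-methoxyphenyl]-5,7-dihydroxy-6,8-dimethoxy-4H-chromen-4-one
Conditions: I2 (0.2 equiv), DMSO, 110 °C
Reagents that add atoms: none
Why: Iodine-catalysed dehydrogenation in DMSO (C3 iodination through the enol, loss of HI, DMSO as terminal oxidant) is the standard flavanone-to-flavone oxidation and tolerates free 5- and 7-hydroxyls, ring A has no free CH to iodinate, and reversible opening to the 2'-hydroxychalcone is harmless because ring A is symmetric and the chalcone is oxidised to the same flavone.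

Step 10
Reactants: 18 2-[3,4-bis(benzyloxy)-5-methoxyphenyl]-5,7-dihydroxy-6,8-dimethoxy-4H-chromen-4-one
Product: 19 5,7,3',4'-tetrahydroxy-6,8,5'-trimethoxyflavone
Conditions: H2 (1 atm), Pd/C (10 wt % Pd), EtOAc/MeOH, 25 °C
Reagents that add atoms: none
Why: Hydrogenolysis of aryl benzyl ethers over palladium at ambient pressure is faster than reduction of the flavone C2=C3 bond and leaves the three methyl ethers in place, so the two ring B hydroxyls are freed to give the achiral target.

## Compound list

1 | 3,4-dihydroxy-5-methoxybenzaldehyde | COc1cc(C=O)cc(O)c1O | starting material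
2 | 3,4-bis(benzyloxy)-5-methoxybenzaldehyde | COc1cc(C=O)cc(OCc2ccccc2)c1OCc1ccccc1 | intermediate
3 | (E)-1-methoxy-3-(trimethylsilyloxy)buta-1,3-diene | CO/C=C/C(=C)O[Si](C)(C)C | starting material
4 | 2-[3,4-bis(benzyloxy)-5-methoxyphenyl]-6-methoxy-4-(trimethylsilyloxy)-3,6-dihydro-2H-pyran (racemic, C2/C6 diastereomers, not isolated) | COC1C=C(O[Si](C)(C)C)CC(c2cc(OC)c(OCc3ccccc3)c(OCc3ccccc3)c2)O1 | intermediate
5 | 2-[3,4-bis(benzyloxy)-5-methoxyphenyl]-2,3-dihydro-4H-pyran-4-one (racemic) | O=C1C=COC(c2cc(OC)c(OCc3ccccc3)c(OCc3ccccc3)c2)C1 | intermediate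
6 | 2-[3,4-bis(benzyloxy)-5-methoxyphenyl]-6-chloro-5-(phenylthio)tetrahydro-4H-pyran-4-one (diastereomer mixture, not isolated) | O=C1CC(c2cc(OC)c(OCc3ccccc3)c(OCc3ccccc3)c2)OC(Cl)C1Sc1ccccc1 | intermediate
7 | 2-[3,4-bis(benzyloxy)-5-methoxyphenyl]-5-(phenylthio)-2,3-dihydro-4H-pyran-4-one (racemic) | O=C1CC(c2cc(OC)c(OCc3ccccc3)c(OCc3ccccc3)c2)OC=C1Sc1ccccc1 | intermediate
8 | 2-[3,4-bis(benzyloxy)-5-methoxyphenyl]-5-(phenylsulfinyl)-2,3-dihydro-4H-pyran-4-one (racemic, both sulfur epimers) | O=C1CC(c2cc(OC)c(OCc3ccccc3)c(OCc3ccccc3)c2)OC=C1S(=O)c1ccccc1 | intermediate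
9 | methyl methoxyacetate | COCC(=O)OC | starting material
10 | methyl 2,4-dimethoxy-3-oxobutanoate (racemic) | COCC(=O)C(OC)C(=O)OC | intermediate
11 | methyl 2,4-dimethoxy-3-(trimethylsilyloxy)but-2-enoate (E/Z mixture) | COCC(O[Si](C)(C)C)=C(OC)C(=O)OC | intermediate
12 | lithium 1,2,4-trimethoxy-3-(trimethylsilyloxy)buta-1,3-dien-1-olate (not isolated) | CO/C=C(O[Si](C)(C)C)/C(OC)=C(/OC)[O-].[Li+] | intermediate
13 | 1,2,4-trimethoxy-1,3-bis(trimethylsilyloxy)buta-1,3-diene (one geometric isomer drawn) | CO/C=C(O[Si](C)(C)C)/C(OC)=C(/OC)O[Si](C)(C)C | intermediate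
14 | 2-[3,4-bis(benzyloxy)-5-methoxyphenyl]-5,6,8-trimethoxy-4a-(phenylsulfinyl)-5,7-bis(trimethylsilyloxy)-2,3,4a,5,8,8a-hexahydro-4H-chromen-4-one (cis ring fusion, diastereomer mixture, not isolated) | O=C1CC(c2cc(OC)c(OCc3ccccc3)c(OCc3ccccc3)c2)OC2C(OC)C(O[Si](C)(C)C)=C(OC)C(OC)(O[Si](C)(C)C)C12S(=O)c1ccccc1 | intermediate
15 | 2-[3,4-bis(benzyloxy)-5-methoxyphenyl]-5,6,8-trimethoxy-5,7-bis(trimethylsilyloxy)-2,3,5,8-tetrahydro-4H-chromen-4-one (diastereomer mixture, not isolated) | O=C1CC(c2cc(OC)c(OCc3ccccc3)c(OCc3ccccc3)c2)OC2=C1C(OC)(O[Si](C)(C)C)C(OC)=C(O[Si](C)(C)C)C2OC | intermediate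
16 | 2-[3,4-bis(benzyloxy)-5-methoxyphenyl]-6,8-dimethoxy-5,7-bis(trimethylsilyloxy)chroman-4-one (racemic, not isolated) | O=C1CC(c2cc(OC)c(OCc3ccccc3)c(OCc3ccccc3)c2)Oc2c(OC)c(O[Si](C)(C)C)c(OC)c(O[Si](C)(C)C)c12 | intermediate
17 | 2-[3,4-bis(benzyloxy)-5-methoxyphenyl]-5,7-dihydroxy-6,8-dimethoxychroman-4-one (racemic) | O=C1CC(c2cc(OC)c(OCc3ccccc3)c(OCc3ccccc3)c2)Oc2c(OC)c(O)c(OC)c(O)c12 | intermediate
18 | 2-[3,4-bis(benzyloxy)-5-methoxyphenyl]-5,7-dihydroxy-6,8-dimethoxy-4H-chromen-4-one | O=c1cc(-c2cc(OC)c(OCc3ccccc3)c(OCc3ccccc3)c2)oc2c(OC)c(O)c(OC)c(O)c12 | intermediate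
19 | 5,7,3',4'-tetrahydroxy-6,8,5'-trimethoxyflavone | COc1cc(-c2cc(=O)c3c(O)c(OC)c(O)c(OC)c3o2)cc(O)c1O | target

## Step count and risks

Total step count: 10. Longest linear sequence: 7 (steps 1, 2, 3, 4, 8, 9, 10). The diene branch (steps 5–7) joins at step 8.

**Step 8 (the labelled step).**
- What may go wrong: the cycloaddition may be too slow on a push–pull alkene. Silyl transfer from the ketene acetal to the sulfoxide oxygen may consume both partners. The reaction may stop after the first C–C bond and expel the ring oxygen from C8a. The 2- and 4-methoxy donors may erode the regiocontrol.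
- Fallback: this uses known chemistry only. Ring A is bought and its two methoxy groups are put on last. It sets out from 2 and comes back at 18.
- Claisen–Schmidt condensation of 2 with commercial 2'-hydroxy-4',6'-bis(methoxymethoxy)acetophenone (KOH, EtOH, 25 °C) should give the chalcone F1.
- Oxidative cyclisation (I2 cat., DMSO, 110 °C) should give the 5,7-bis(methoxymethoxy)flavone F2.
- HCl in MeOH at 50 °C should give the 5,7-dihydroxyflavone F3.
- Two equivalents of NBS in DMF at 0 °C should brominate the phloroglucinol-type ring A at its only free positions to the 6,8-dibromoflavone F4.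
- Ullmann-type methoxylation (NaOMe, CuBr, DMF/MeOH, 110 °C), a known exchange on 6,8-dibromo-5,7-dihydroxyflavones, should replace both bromides and deliver 18 for step 10.

**Step 7.**
- What may go wrong: γ-deprotonation may be incomplete. C-silylation, hydrolysis or silyl migration may occur on handling. The C3=C4 bond may form with the geometry that cannot reach the s-cis conformer.
- Fallback: this is an anionic, stepwise formation of the same two bonds without any silyl diene. It sets out from 10 (with 8 as partner) and comes back at 17.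
- Double deprotonation of 10 (NaH, then n-BuLi, THF, 0 °C) should give the 2,4-dianion F5.
- The C4 carbanion of F5 should add at −78 °C to C6 of 8, giving after NH4Cl quench the Michael adduct F6.
- Warming in toluene at 80 °C should expel benzenesulfenic acid by syn elimination, giving the 6-substituted dihydropyranone F7.
- NaOMe in MeOH should then close ring A by Claisen-type acylation of the extended enolate at C5 of the pyranone (target C4a). Loss of methanol and tautomerisation give 17. Any chalcone formed by opening of ring C recloses to the same flavanone.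

**Step 3.**
- What may go wrong: addition of the sulfenyl chloride to the deactivated enol ether bond may be sluggish. Ring C may open at the 6-chloro stage. Sulfenylation may occur at C3 through the enol.
- Fallback: ring C is built with the sulfoxide already in place. It sets out from 2 and comes back at 8, bypassing steps 2–4.
- NaIO4 oxidation of commercial 1-(phenylthio)propan-2-one should give 1-(phenylsulfinyl)propan-2-one F8.
- Two equivalents of LDA (THF, −78 → 0 °C) should give its dilithium dianion F9.
- The terminal carbanion of F9 should add to aldehyde 2 to give the δ-hydroxy-β-keto sulfoxide F10.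
- N,N-dimethylformamide dimethyl acetal (toluene, 25 → 60 °C) should condense at the doubly activated CH2 to the enaminone F11.
- In F11 the hydroxyl should displace dimethylamine and close the dihydropyranone 8. This is the known way from δ-hydroxy-β-dicarbonyl compounds to 5-acceptor-substituted 2,3-dihydropyran-4-ones.

## Further compounds

F1 | step 8 | (E)-3-[3,4-bis(benzyloxy)-5-methoxyphenyl]-1-[2-hydroxy-4,6-bis(methoxymethoxy)phenyl]prop-2-en-1-one | COCOc1cc(O)c(C(=O)/C=C/c2cc(OC)c(OCc3ccccc3)c(OCc3ccccc3)c2)c(OCOC)c1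
F2 | step 8 | 2-[3,4-bis(benzyloxy)-5-methoxyphenyl]-5,7-bis(methoxymethoxy)-4H-chromen-4-one | COCOc1cc(OCOC)c2c(=O)cc(-c3cc(OC)c(OCc4ccccc4)c(OCc4ccccc4)c3)oc2c1
F3 | step 8 | 2-[3,4-bis(benzyloxy)-5-methoxyphenyl]-5,7-dihydroxy-4H-chromen-4-one | O=c1cc(-c2cc(OC)c(OCc3ccccc3)c(OCc3ccccc3)c2)oc2cc(O)cc(O)c12
F4 | step 8 | 2-[3,4-bis(benzyloxy)-5-methoxyphenyl]-6,8-dibromo-5,7-dihydroxy-4H-chromen-4-one | O=c1cc(-c2cc(OC)c(OCc3ccccc3)c(OCc3ccccc3)c2)oc2c(Br)c(O)c(Br)c(O)c12
F5 | step 7 | sodium lithium 2,4-dianion of methyl 2,4-dimethoxy-3-oxobutanoate | COC=C([O-])C(OC)=C([O-])OC.[Na+].[Li+]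
F6 | step 7 | methyl 4-{6-[3,4-bis(benzyloxy)-5-methoxyphenyl]-4-oxo-3-(phenylsulfinyl)tetrahydro-2H-pyran-2-yl}-2,4-dimethoxy-3-oxobutanoate (diastereomer mixture) | COC(=O)C(OC)C(=O)C(OC)C1OC(c2cc(OC)c(OCc3ccccc3)c(OCc3ccccc3)c2)CC(=O)C1S(=O)c1ccccc1
F7 | step 7 | methyl 4-{2-[3,4-bis(benzyloxy)-5-methoxyphenyl]-4-oxo-3,4-dihydro-2H-pyran-6-yl}-2,4-dimethoxy-3-oxobutanoate (diastereomer mixture) | COC(=O)C(OC)C(=O)C(OC)C1=CC(=O)CC(c2cc(OC)c(OCc3ccccc3)c(OCc3ccccc3)c2)O1
F8 | step 3 | 1-(phenylsulfinyl)propan-2-one (racemic) | CC(=O)CS(=O)c1ccccc1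
F9 | step 3 | dilithium dianion of 1-(phenylsulfinyl)propan-2-one | [Li+].[Li+].C=C([O-])[CH-]S(=O)c1ccccc1
F10 | step 3 | 4-[3,4-bis(benzyloxy)-5-methoxyphenyl]-4-hydroxy-1-(phenylsulfinyl)butan-2-one (diastereomer mixture) | O=C(CC(O)c1cc(OC)c(OCc2ccccc2)c(OCc2ccccc2)c1)CS(=O)c1ccccc1
F11 | step 3 | 5-[3,4-bis(benzyloxy)-5-methoxyphenyl]-1-(dimethylamino)-5-hydroxy-2-(phenylsulfinyl)pent-1-en-3-one | CN(C)C=C(C(=O)CC(O)c1cc(OC)c(OCc2ccccc2)c(OCc2ccccc2)c1)S(=O)c1ccccc1
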